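The data stem from a simulated flask for an exercise; noise was put on by code.

**Late times.** Late times are what you need: the flask is read at 40 h, and Thursday's run, which carries the same 0.74 mM of free catalyst, stops at 25.0 h.

| flask | left-handed substrate | right-handed substrate | solid reagent | free catalyst | remark | time |
|---|---|---|---|---|---|---|
| Tuesday's | 1 M | 1 M | 1.2 M | 1 mM | run made earlier |  |
| Saturday's | 1 M | 1 M | 1.2 M | 1.6 mM | run made earlier |  |
| Thursday's | 1 M | 1 M | 0.60 M | 0.74 mM | run made earlier |  |
| flask | 1.0 M | 1.0 M | 1.20 M | 0.74 mM |  | 40 h |

- Tuesday's (time / h: left-handed product / %): 2.00: 0.2; 6.00: 0.1; 12.0: 1.1; 15.0: 1.6; 25.0: 3.3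
- Saturday's (time / h: left-handed product / %): 5.00: 0.4; 10.0: 0.9; 15.0: 2.5; 20.0: 3.4; 25.0: 4.9
- Thursday's (time / h: left-handed product / %): 5.00: 0; 10.0: 1.3; 15.0: 0.9; 20.0: 2.6; 25.0: 3.1

(scatter of a reading: 0.5 percentage points)

- how much left-handed product there is at 40 h, in percent of the left-handed substrate and right-handed substrate together charged
- the change that raises the amount of left-handed product at 40 h, in percent of the left-handed substrate and right-handed substrate together charged most ("none" if none brings more than 2 percentage points) (green / teal / red / none)
- amount of left-handed product at 40 h, in percent of the left-handed substrate and right-handed substrate together charged, after green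

- green: doubling the dissolution coefficient of the solid reagent, all else as stated
- teal: doubling the solubility of the solid reagent, all else as stated
- red: doubling the amount of free catalyst, all else as stated

- free catalyst is single-handed; left-handed substrate and right-handed substrate are mirror images of each other, charged as a racemate, each of them at the stated concentration
- as a solid, counted per litre of solution: solid reagent
- at the start none of the solid reagent is in solution

**Which numbers.** Take the settings in turn. Thursday's solid reagent is half of Tuesday's and its free catalyst is 0.74 mM against 1 mM, so two settings differ between them, and their last readings differ by 0.2 percentage points, less than the scatter of 0.5 points. Saturday's 1.6 mM of free catalyst against Tuesday's 1 mM moves that reading by 1.6 points. Now define the late gain as the points of left-handed product a run adds between its readings at 15.0 h and 25.0 h, a mean slope standing in for the curve; over that 10.0 h, Thursday's run gives 2.2 points. Over the remaining 15.0 h it adds 3.3 points, more than either setting moved, so the late gain is the number to know well.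

**My reckoning.** My estimate is 3.1 % plus that, 6.40 %, give or take 1.5 points from the scatter of both readings it rests on, and it runs low if the curve keeps steepening. Saturday, with twice Thursday's catalyst and twice its solid reagent, has a late gain of 2.4 points, a gap to Thursday's smaller than the 0.71 points scatter of a gain, so I would not bet on red.

**The forecast.** The forecast gives 5.2 %, red, and 6.5 % after green, reading that “the rate is about first order in catalyst”. My estimate is higher than its 5.2 %.

**The flask.** The flask gives 6.28 %. The best change is teal, doubling the solubility, with 7.1 points; green brings 4.3 points, reaching 10.6 %, and red brings 1.9 points, less than the 2 points that counts.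

    free catalyst + left-handed substrate ⇌ catalyst intermediate A (K = 1.20 L mol⁻¹, k = 3.10 L mol⁻¹ min⁻¹)
    free catalyst + right-handed substrate ⇌ catalyst intermediate B (K = 9.70 L mol⁻¹, k = 23.0 L mol⁻¹ min⁻¹)
    partner + catalyst intermediate A → free catalyst + left-handed product (k = 8.80 L mol⁻¹ min⁻¹)
    partner + catalyst intermediate B → free catalyst + right-handed product (k = 3.10 L mol⁻¹ min⁻¹)
    solid reagent ⇌ partner, rate k5*(cs5 - [partner]) while solid is left; crystals form when [partner] > cs5 (solubility = 0.360 M, k = 8.70 × 10⁻⁴ min⁻¹)

**Longer standing.** The neighbouring flask differs in time, read at 6.0 d. Carrying 2.2 points per 10.0 h onward from 6.28 % reckons 29.2 % for it. That neighbouring flask gives 19.6 %, with solid reagent, the limiting reagent, at 0 % and c(partner) at 1.42 × 10⁻⁵ M.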